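## Retrosynthetic overview

1. Numbering: C1 quaternary carbinol, C2 ketone, C3=C4, C5 CHOH, C6 CHOBz, C7 CH2OBz. The strategy rests on the chain C7–C1(O)–C2–C3=C4 of the single six-membered carbocycle C1–C6. Read with C7 as CO2H and C2 as CH2, it is a γ,δ-unsaturated α-oxy acid whose alkene lies inside the ring, which is the imprint of an ester-enolate [3,3] shift.
2. End game (no ring formed): C2=O comes from allylic C–H oxidation, both benzoates from a C6/C7 diol, and C7H2OH from the carboxylic acid.
3. Key disconnection C1–C2 (C4–O restored): the cyclohexenecarboxylic acid comes from the silyl ketene acetal C1=C7 of a 6-vinyl δ-lactone (ring O–C4–C5–C6–C1–C7). The C4 carbinol centre is traded for the quaternary C1.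
4. The lactone comes from oxidative lactonisation of a hept-1-ene-3,7-diol, made by chelation-controlled vinyl addition to a D-arabinopyranose lactol. Arabinose C2 and C3 become C5 and C6.
5. Ring order: the sugar pyranose is opened, the δ-lactone ring is formed, and that ring is contracted to the carbocycle, the only ring of the target.

Key step: step 8

Remarks on the chemistry (assumptions):
- The lactone α-carbon (C1) is planarised in step 8, so its configuration in the precursor is free. The L-gulo lactone, which D-arabinose delivers directly, is assumed to serve as well as its C2 epimer.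
- In the boat array the C6–O bond must stand pseudo-axial, anti to the incoming C2. A five-membered acetal across the C1 and C6 oxygens cannot adopt this geometry and is avoided.
- An ether at C6 would be aligned for β-elimination from the enolate. This oxygen is therefore carried through enolisation as its lithium alkoxide.
- Abbreviations: MOM = CH2OCH3, PMB = 4-methoxybenzyl. Carbocycles are named with the target numbering.

## Route

Step 1
Reactants: 1 D-arabinose; 2 allyl alcohol
Product: 3 allyl β-D-arabinopyranoside
Conditions: 2 (solvent), TsOH·H2O (cat.), 80 °C; crystallisation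
Reagents that add atoms: allyl alcohol (2), C=CCO
Why: Fischer glycosidation under equilibrating acid should favour the pyranoside with the axial, anomerically stabilised allyloxy group, which masks the sugar C1 and leaves the three ring hydroxyls open without touching a stereocentre of the target.

Step 2
Reactants: 3 allyl β-D-arabinopyranoside; 4 4-methoxybenzyl chloride
Product: 6 allyl 3-O-(4-methoxybenzyl)-β-D-arabinopyranoside, via 3,4-O-dibutylstannylene acetal 5 (not isolated)
Conditions: Bu2SnO (1.1 equiv), toluene, reflux, Dean–Stark; then 4 (1.3 equiv), Bu4NI (cat.), 90 °C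
Reagents that add atoms: 4-methoxybenzyl chloride (4), COc1ccc(CCl)cc1
Why: In this stannylene-acetal-directed alkylation the tin acetal forms on the cis-3,4-diol and activates its equatorial oxygen O3, so the oxygen that becomes C6–O is singled out from O2 and O4.

Step 3
Reactants: 6 allyl 3-O-PMB-β-D-arabinopyranoside; 7 chloromethyl methyl ether
Product: 8 allyl 2,4-di-O-(methoxymethyl)-3-O-(4-methoxybenzyl)-β-D-arabinopyranoside
Conditions: 7 (4 equiv), iPr2NEt (6 equiv), Bu4NI (cat.), CH2Cl2, 0 → 40 °C
Reagents that add atoms: chloromethyl methyl ether (7), COCCl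
Why: Standard O-alkylation with an α-chloro ether caps O2 and O4 (the future C5–O and C1–O) with a small, base-stable and chelating acetal group.

Step 4
Reactants: 8 allyl 2,4-di-O-MOM-3-O-PMB-β-D-arabinopyranoside
Product: 10 2,4-di-O-(methoxymethyl)-3-O-(4-methoxybenzyl)-D-arabinopyranose (lactol; anomeric mixture), via prop-1-enyl glycoside 9 (not isolated)
Conditions: [Ir(cod)(PMePh2)2]PF6 (cat., H2-activated), THF, rt; then 0.5 M HCl, acetone/H2O, rt
Reagents that add atoms: none
Why: Iridium-hydride-catalysed allyl-to-propenyl isomerisation followed by mild enol-ether hydrolysis frees the anomeric hydroxyl under conditions that MOM and PMB ethers tolerate.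

Step 5
Reactants: 10 2,4-di-O-MOM-3-O-PMB-D-arabinopyranose; 11 vinylmagnesium bromide
Product: 12 1,2-dideoxy-4,6-di-O-(methoxymethyl)-5-O-(4-methoxybenzyl)-D-gluco-hept-1-enitol (3,7-diol)
Conditions: 11 (4 equiv, THF), MgBr2·OEt2 (2 equiv), CH2Cl2, −40 °C → rt; aqueous work-up
Reagents that add atoms: vinylmagnesium bromide (11), C=C[Mg]Br
Why: In this Grignard addition to the open aldehyde tautomer under Cram-chelate control, magnesium bridges the carbonyl oxygen and the α-OMOM oxygen and vinyl attacks the face that carries only H, which should set the new carbinol (C4 of the target numbering) syn to the C5 oxygen (D-gluco), the configuration later relayed to C1.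

Step 6
Reactants: 12 D-gluco-hept-1-enitol 3,7-diol
Product: 14 6,7-dideoxy-2,4-di-O-(methoxymethyl)-3-O-(4-methoxybenzyl)-L-gulo-hept-6-enono-1,5-lactone, via pyranose lactol 13 (not isolated)
Conditions: TEMPO (0.2 equiv), PhI(OAc)2 (2.5 equiv), CH2Cl2, rt
Reagents that add atoms: none
Why: In this oxoammonium-mediated oxidative lactonisation of a 1,5-diol the primary alcohol is oxidised selectively, the aldehyde closes onto the allylic hydroxyl to the six-membered lactol 13, and 13 is oxidised on to the δ-lactone with no stereocentre affected.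

Step 7
Reactants: 14 3-O-PMB L-gulo-heptenonolactone
Product: 15 6,7-dideoxy-2,4-di-O-(methoxymethyl)-L-gulo-hept-6-enono-1,5-lactone (free 3-OH; vinyl cis to the 4-OMOM group)
Conditions: DDQ (1.3 equiv), CH2Cl2/pH 7 buffer (10:1), 0 °C → rt
Reagents that add atoms: none
Why: Oxidative PMB cleavage (hydride abstraction to the benzylic oxocarbenium ion, then hydrolysis) is neutral enough for the lactone, the MOM ethers and the vinyl group, and it uncovers the β-hydroxyl that is needed as an alkoxide in step 8.

Step 8
Reactants: 15 2,4-di-O-MOM-L-gulo-hept-6-enono-1,5-lactone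
Product: 19 (1S,5R,6S)-6-hydroxy-1,5-bis(methoxymethoxy)cyclohex-3-ene-1-carboxylic acid, via dilithium alkoxide enolate 16 (not isolated), via bis(trimethylsilyl) ketene acetal 17 (not isolated), via trimethylsilyl ester 18 (not isolated)
Conditions: LDA (2.6 equiv), THF, −78 → −40 °C; Me3SiCl (5 equiv), −78 °C → rt; solvent change to toluene, 100 °C; then 1 M HCl, THF, rt
Reagents that add atoms: none
Why: LDA first makes the C6 lithium alkoxide and then removes H–C1 to give 16 (the dianion logic of the Fráter–Seebach alkylation), in which the β-oxygen is an oxide and cannot leave, so the E1cB loss that threatens β-alkoxy sugar-lactone enolates is shut off before Me3SiCl converts 16 into 17. On heating, 17 undergoes a concerted suprafacial [3,3] shift through the array C1=C7–O–C4–C3=C2, in which C1–C2 forms, C4–O breaks, the alkene moves to C3=C4 and C7 becomes the silyl ester 18, which is hydrolysed to 19 on work-up. The closest known reaction type is the Ireland–Claisen ring contraction of alkenyl-lactone silyl ketene acetals to cycloalkenecarboxylic acids, here combined with the dianionic Ireland–Claisen variant of β-hydroxy esters. The carbocycle C1–C6 is closed pericyclically by contraction of the lactone ring, and because C1 and C4 are tied by the two-atom bridge C6–C5 only a boat-shaped, bicyclo[2.2.2]octene-like transition state is possible. The one new stereocentre, C1, is controlled by C4: the vinyl group sits on the lactone face syn to the C5 oxygen and can reach only that face of C1=C7, so C7 ends cis to the C6 oxygen and the C1 oxygen cis to the C5 oxygen, as in the target, while the C4 centre is consumed. The step needs silylation before any retro-aldol or elimination and a single [3,3] pathway, which the oxide at C6, the low enolisation temperature, the small MOM groups next to the reacting termini and the absence of any other allyl vinyl ether unit should secure.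

Step 9
Reactants: 19 hydroxy acid
Product: 20 (1R,5R,6S)-1-(hydroxymethyl)-1,5-bis(methoxymethoxy)cyclohex-3-en-6-ol (target numbering)
Conditions: LiAlH4 (4 equiv), THF, 0 °C → reflux
Reagents that add atoms: none
Why: Hydride reduction of the carboxylic acid through its aluminium carboxylate gives the neopentyl primary alcohol C7, while the acetal ethers and the isolated alkene are inert to LiAlH4.

Step 10
Reactants: 20 C6/C7 diol; 21 benzoyl chloride
Product: 22 [(1R,5R,6S)-6-(benzoyloxy)-1,5-bis(methoxymethoxy)cyclohex-3-en-1-yl]methyl benzoate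
Conditions: 21 (3 equiv), pyridine, DMAP (cat.), 0 → 40 °C
Reagents that add atoms: benzoyl chloride (21), O=C(Cl)c1ccccc1
Why: DMAP-catalysed acylation esterifies the only two free hydroxyls (C7–OH and C6–OH) in one operation, and no regioselectivity is needed because C1–O and C5–O are still masked.

Step 11
Reactants: 22 dibenzoate
Product: 23 [6-(benzoyloxy)-2-hydroxy-1,5-bis(methoxymethoxy)cyclohex-3-en-1-yl]methyl benzoate (C1, C5 and C6 as in 22; C2 configuration immaterial)
Conditions: SeO2 (2 equiv), 1,4-dioxane, 90 °C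
Reagents that add atoms: selenium dioxide, O=[Se]=O
Why: Allylic hydroxylation by SeO2 (ene reaction, then [2,3]-sigmatropic shift) returns oxygen to the carbon that loses hydrogen without net alkene transposition, and the ene step should choose C2–H because selenium attack at C4 puts the developing positive charge on C3, away from the inductively withdrawing C5 oxygen; the new C2 centre is erased in step 12, where any enone formed by over-oxidation converges.

Step 12
Reactants: 23 C2 allylic alcohol
Product: 24 [(1R,5R,6S)-6-(benzoyloxy)-1,5-bis(methoxymethoxy)-2-oxocyclohex-3-en-1-yl]methyl benzoate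
Conditions: Dess–Martin periodinane (1.5 equiv), CH2Cl2, rt
Reagents that add atoms: none
Why: Dess–Martin oxidation of the secondary allylic alcohol gives the enone under near-neutral conditions, and because C1 is quaternary no β-elimination of the C6 benzoate can follow.

Step 13
Reactants: 24 bis-MOM enone
Product: 25 [(1R,5R,6S)-6-(benzoyloxy)-1,5-dihydroxy-2-oxocyclohex-3-en-1-yl]methyl benzoate (target)
Conditions: TFA/CH2Cl2/H2O (10:10:1), 0 °C → rt
Reagents that add atoms: none
Why: Acid-catalysed acetal hydrolysis removes both MOM groups (the electron-poor carbinols leave readily from the protonated acetal), and acidic rather than basic or fluoride conditions should avoid benzoate migration to the freed C1 and C5 hydroxyls.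

## Compound list

1 | D-arabinose | O=C[C@@H](O)[C@H](O)[C@H](O)CO | starting material
2 | allyl alcohol | C=CCO | starting material
3 | allyl β-D-arabinopyranoside | C=CCO[C@H]1[C@@H](O)[C@H](O)[C@H](O)CO1 | intermediate
4 | 4-methoxybenzyl chloride | COc1ccc(CCl)cc1 | starting material
5 | allyl 3,4-O-(dibutylstannanediyl)-β-D-arabinopyranoside | C=CCO[C@H]1[C@@H](O)[C@@H]2O[Sn](CCCC)(CCCC)O[C@@H]2CO1 | intermediate
6 | allyl 3-O-PMB-β-D-arabinopyranoside | C=CCO[C@H]1[C@@H](O)[C@H](OCc2ccc(OC)cc2)[C@H](O)CO1 | intermediate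
7 | chloromethyl methyl ether | COCCl | starting material
8 | allyl 2,4-di-O-MOM-3-O-PMB-β-D-arabinopyranoside | C=CCO[C@H]1[C@@H](OCOC)[C@H](OCc2ccc(OC)cc2)[C@H](OCOC)CO1 | intermediate
9 | (E)-prop-1-enyl 2,4-di-O-MOM-3-O-PMB-β-D-arabinopyranoside | C/C=C/O[C@H]1[C@@H](OCOC)[C@H](OCc2ccc(OC)cc2)[C@H](OCOC)CO1 | intermediate
10 | 2,4-di-O-MOM-3-O-PMB-D-arabinopyranose | OC1[C@@H](OCOC)[C@H](OCc2ccc(OC)cc2)[C@H](OCOC)CO1 | intermediate
11 | vinylmagnesium bromide | C=C[Mg]Br | starting material
12 | 1,2-dideoxy-4,6-di-O-MOM-5-O-PMB-D-gluco-hept-1-enitol | C=C[C@H](O)[C@@H](OCOC)[C@H](OCc1ccc(OC)cc1)[C@H](OCOC)CO | intermediate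
13 | 6,7-dideoxy-2,4-di-O-MOM-3-O-PMB-L-gulo-hept-6-enopyranose | O1[C@@H](C=C)[C@@H](OCOC)[C@H](OCc2ccc(OC)cc2)[C@H](OCOC)C1O | intermediate
14 | 6,7-dideoxy-2,4-di-O-MOM-3-O-PMB-L-gulo-hept-6-enono-1,5-lactone | O1[C@@H](C=C)[C@@H](OCOC)[C@H](OCc2ccc(OC)cc2)[C@H](OCOC)C1=O | intermediate
15 | 6,7-dideoxy-2,4-di-O-MOM-L-gulo-hept-6-enono-1,5-lactone (key-step precursor) | O1[C@@H](C=C)[C@@H](OCOC)[C@H](O)[C@H](OCOC)C1=O | intermediate
16 | dilithium alkoxide enolate of 15 | O1[C@@H](C=C)[C@@H](OCOC)[C@H]([O-])C(OCOC)=C1[O-].[Li+].[Li+] | intermediate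
17 | bis(trimethylsilyl) ketene acetal (C1=C7) | O1[C@@H](C=C)[C@@H](OCOC)[C@H](O[Si](C)(C)C)C(OCOC)=C1O[Si](C)(C)C | intermediate
18 | trimethylsilyl 1,5-bis(MOM-oxy)-6-(trimethylsilyloxy)cyclohex-3-ene-1-carboxylate | C[Si](C)(C)OC(=O)[C@]1(OCOC)CC=C[C@@H](OCOC)[C@@H]1O[Si](C)(C)C | intermediate
19 | (1S,5R,6S)-6-hydroxy-1,5-bis(MOM-oxy)cyclohex-3-ene-1-carboxylic acid (key-step product) | OC(=O)[C@]1(OCOC)CC=C[C@@H](OCOC)[C@@H]1O | intermediate
20 | (1R,5R,6S)-1-(hydroxymethyl)-1,5-bis(MOM-oxy)cyclohex-3-en-6-ol | OC[C@]1(OCOC)CC=C[C@@H](OCOC)[C@@H]1O | intermediate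
21 | benzoyl chloride | O=C(Cl)c1ccccc1 | starting material
22 | C6,C7-dibenzoate of 20 | O=C(OC[C@]1(OCOC)CC=C[C@@H](OCOC)[C@@H]1OC(=O)c1ccccc1)c1ccccc1 | intermediate
23 | C2 allylic alcohol | O=C(OC[C@]1(OCOC)C(O)C=C[C@@H](OCOC)[C@@H]1OC(=O)c1ccccc1)c1ccccc1 | intermediate
24 | bis-MOM enone | O=C(OC[C@]1(OCOC)C(=O)C=C[C@@H](OCOC)[C@@H]1OC(=O)c1ccccc1)c1ccccc1 | intermediate
25 | [(1R,5R,6S)-6-(benzoyloxy)-1,5-dihydroxy-2-oxocyclohex-3-en-1-yl]methyl benzoate | O=C(OC[C@]1(O)C(=O)C=C[C@@H](O)[C@@H]1OC(=O)c1ccccc1)c1ccccc1 | target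

## Step count and risks

Total step count: 13. Longest linear sequence: 13 steps, from D-arabinose.

The three steps most likely to fail are these.

1. Step 8.
   - What may go wrong: the second deprotonation next to the alkoxide may be slow. The alkoxide may scramble by retro-aldol/aldol on warming. The strained boat transition state may lie so high that the ketene acetal decays before it rearranges.
   - Fallback (same C1–C2 bond, but a base-free thermal Claisen rearrangement of an enol ether instead of an ester enolate): it sets out from 14 and returns at 20.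
   - Lactone 14 is reduced with iBu2AlH (toluene, −78 °C) to lactol 13.
   - Lactol 13 is mesylated and eliminated in one pot (MsCl, Et3N, then DBU, CH2Cl2, reflux) to the 2-alkoxy glycal 1,5-anhydro-6,7-dideoxy-2,4-di-O-MOM-3-O-PMB-L-xylo-hepta-1,6-dienitol F1.
   - Heating F1 in 1,2-dichlorobenzene (about 200 °C, sealed tube) should give, through the same boat array, 1,5-bis(MOM-oxy)-6-(PMB-oxy)cyclohex-3-ene-1-carbaldehyde F2.
   - NaBH4 in MeOH reduces F2 to the C7 primary alcohol F3, and DDQ in wet CH2Cl2 frees the C6 hydroxyl to give 20.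

2. Step 11.
   - What may go wrong: the ene reaction may be sluggish on an alkene deactivated by three nearby C–O bonds. The C5 carbinol hydrogen may be abstracted in competition, with loss of that stereocentre. The substrate may degrade on prolonged heating.
   - Fallback (the C2 oxygen is brought in with the vinyl group, so no C–H oxidation is needed): it sets out from 15 and returns at 24.
   - Cross-metathesis of 15 with vinylboronic acid pinacol ester (second-generation Hoveyda–Grubbs catalyst, CH2Cl2, reflux) gives the (E)-7-(pinacolboryl) lactone F4.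
   - Under the conditions of step 8, F4 should rearrange to the C2 allylboronate acid F5.
   - NaBO3·4H2O in THF/H2O oxidises F5 with retention to the 2,6-dihydroxy acid F6.
   - LiAlH4 reduces F6 to the C2,C6,C7-triol F7.
   - MnO2 (CH2Cl2) oxidises only the allylic C2 hydroxyl of F7 to the enone diol F8, and double benzoylation as in step 10 leads to 24.

3. Step 5.
   - What may go wrong: chelate control may erode through competition from a six-membered chelate to the β-OPMB oxygen or from open Felkin–Anh attack in the coordinating solvent, which gives poor facial selectivity at the new carbinol.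
   - Fallback (stereospecific inversion instead of stereoselective addition): it sets out from 10 through the unwanted adduct and returns at 12.
   - The separated D-manno-hept-1-enitol epimer F9 is silylated at the primary hydroxyl (TBSCl, imidazole, DMF) to the 7-O-TBS ether F10.
   - Mitsunobu reaction of F10 (4-nitrobenzoic acid, PPh3, DIAD, toluene) inverts the allylic carbinol to the D-gluco 3-O-(4-nitrobenzoate) F11.
   - K2CO3 in MeOH gives the D-gluco 7-O-TBS ether F12, and Bu4NF in THF gives 12.

## Further compounds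

F1 | step 8 | 1,5-anhydro-6,7-dideoxy-2,4-di-O-MOM-3-O-PMB-L-xylo-hepta-1,6-dienitol | O1[C@@H](C=C)[C@@H](OCOC)[C@H](OCc2ccc(OC)cc2)C(OCOC)=C1
F2 | step 8 | 1,5-bis(MOM-oxy)-6-(PMB-oxy)cyclohex-3-ene-1-carbaldehyde | O=C[C@]1(OCOC)CC=C[C@@H](OCOC)[C@@H]1OCc1ccc(OC)cc1
F3 | step 8 | [1,5-bis(MOM-oxy)-6-(PMB-oxy)cyclohex-3-en-1-yl]methanol | OC[C@]1(OCOC)CC=C[C@@H](OCOC)[C@@H]1OCc1ccc(OC)cc1
F4 | step 11 | (E)-7-(pinacolboryl)-6,7-dideoxy-2,4-di-O-MOM-L-gulo-hept-6-enono-1,5-lactone | O1[C@@H](/C=C/B2OC(C)(C)C(C)(C)O2)[C@@H](OCOC)[C@H](O)[C@H](OCOC)C1=O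
F5 | step 11 | 6-hydroxy-1,5-bis(MOM-oxy)-2-(pinacolboryl)cyclohex-3-ene-1-carboxylic acid | OC(=O)[C@]1(OCOC)[C@H](B2OC(C)(C)C(C)(C)O2)C=C[C@@H](OCOC)[C@@H]1O
F6 | step 11 | 2,6-dihydroxy-1,5-bis(MOM-oxy)cyclohex-3-ene-1-carboxylic acid | OC(=O)[C@]1(OCOC)[C@H](O)C=C[C@@H](OCOC)[C@@H]1O
F7 | step 11 | 1-(hydroxymethyl)-1,5-bis(MOM-oxy)cyclohex-3-ene-2,6-diol | OC[C@]1(OCOC)[C@H](O)C=C[C@@H](OCOC)[C@@H]1O
F8 | step 11 | 6-hydroxy-1-(hydroxymethyl)-1,5-bis(MOM-oxy)cyclohex-3-en-2-one | OC[C@]1(OCOC)C(=O)C=C[C@@H](OCOC)[C@@H]1O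
F9 | step 5 | 1,2-dideoxy-4,6-di-O-MOM-5-O-PMB-D-manno-hept-1-enitol | C=C[C@@H](O)[C@@H](OCOC)[C@H](OCc1ccc(OC)cc1)[C@H](OCOC)CO
F10 | step 5 | 7-O-TBS ether of F9 | C=C[C@@H](O)[C@@H](OCOC)[C@H](OCc1ccc(OC)cc1)[C@H](OCOC)CO[Si](C)(C)C(C)(C)C
F11 | step 5 | 1,2-dideoxy-4,6-di-O-MOM-3-O-(4-nitrobenzoyl)-5-O-PMB-7-O-TBS-D-gluco-hept-1-enitol | C=C[C@H](OC(=O)c1ccc(cc1)[N+](=O)[O-])[C@@H](OCOC)[C@H](OCc1ccc(OC)cc1)[C@H](OCOC)CO[Si](C)(C)C(C)(C)C
F12 | step 5 | 1,2-dideoxy-4,6-di-O-MOM-5-O-PMB-7-O-TBS-D-gluco-hept-1-enitol | C=C[C@H](O)[C@@H](OCOC)[C@H](OCc1ccc(OC)cc1)[C@H](OCOC)CO[Si](C)(C)C(C)(C)C
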